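**Retrosynthetic overview**
- Target: (2S)-7,4'-dihydroxy-6,8-diprenylflavanone. The last event is removal of one silyl group from the ring B phenol.
- Key disconnection: the O1–C2 bond of ring C (oxa-Michael) and both aryl–prenyl bonds (C8–CH2, C6–CH2) are retraced in one flask. This leads to an acyclic, achiral isomer, the 2',4'-bis(1,1-dimethylallyl) ether of a chalcone.
- Enabling feature: on ring A each prenylated carbon lies ortho to an oxygen (C8 next to O1, C6 next to O7), so each C-prenyl group is the [3,3] image of an O-(1,1-dimethylallyl) ether. The shift that builds the C8–prenyl bond also frees O1, next to the C4 carbonyl and within reach of C2.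
- The chalcone comes from an aryllithium (4-bromoresorcinol bis-ether, Br–Li exchange) and a cinnamoyl Weinreb amide (Horner–Wadsworth–Emmons).
- Ring order: rings A and B are purchased. Ring C is the only ring formed, in the key step.

Key step: step 5

Catalyst choice: whichever of the pseudoenantiomeric quinidine- and quinine-derived thioureas gives the (2S) series is taken; a test run (sign of the circular dichroism bands) shows the sense of induction.
Numbering remark: primed locants refer to ring A of the chalcones (C-1' bears the carbonyl); flavanone locants are used for 15 and 16.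

Step 1
Reactants: 1 2-methylbut-3-en-2-ol
Product: 3 isobutyl 2-methylbut-3-en-2-yl carbonate, via lithium alkoxide 2 (not isolated)
Conditions: n-BuLi, THF, −78 to 0 °C; then ClCO2i-Bu, 0 °C to rt
Reagents that add atoms: isobutyl chloroformate CC(C)COC(=O)Cl
Why: O-acylation of a preformed lithium alkoxide with a chloroformate (carbonate formation) is fast even for a tertiary alcohol and avoids acid that would ionise the tertiary allylic centre.

Step 2
Reactants: 4 4-bromoresorcinol; 3 isobutyl 2-methylbut-3-en-2-yl carbonate
Product: 5 1-bromo-2,4-bis[(2-methylbut-3-en-2-yl)oxy]benzene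
Conditions: 3 (3 equiv), Pd(PPh3)4 (5 mol %), THF, 0–5 °C
Reagents that add atoms: none
Why: In this Tsuji–Trost O-allylation, zerovalent palladium ionises 3 to the 1,1-dimethyl-π-allyl complex with loss of CO2, the isobutoxide deprotonates the phenol, and under kinetic control in the cold the phenoxide attacks the more substituted allyl terminus at both oxygens, while the C–Br bond of the electron-rich ring stays inert at this temperature.

Step 3
Reactants: 6 4-[(tert-butyldimethylsilyl)oxy]benzaldehyde; 7 diethyl {2-[methoxy(methyl)amino]-2-oxoethyl}phosphonate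
Product: 9 (E)-3-{4-[(tert-butyldimethylsilyl)oxy]phenyl}-N-methoxy-N-methylprop-2-enamide, via sodium phosphonate carbanion 8 (not isolated)
Conditions: 7, NaH, THF, 0 °C; then 6, 0 °C to rt
Reagents that add atoms: none
Why: The Horner–Wadsworth–Emmons olefination of an aromatic aldehyde with a stabilised amide phosphonate gives the (E)-alkene under thermodynamic control, and the aryl silyl ether tolerates the preformed, non-nucleophilic carbanion.

Step 4
Reactants: 5 1-bromo-2,4-bis[(2-methylbut-3-en-2-yl)oxy]benzene; 9 (E)-3-{4-[(tert-butyldimethylsilyl)oxy]phenyl}-N-methoxy-N-methylprop-2-enamide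
Product: 12 (E)-1-{2,4-bis[(2-methylbut-3-en-2-yl)oxy]phenyl}-3-{4-[(tert-butyldimethylsilyl)oxy]phenyl}prop-2-en-1-one (chalcone bis-ether), via aryllithium 10 (not isolated), via tetrahedral lithium adduct 11 (not isolated)
Conditions: 5, n-BuLi, THF, −78 °C; then 9, −78 °C; AcOH quench at −78 °C
Reagents that add atoms: none
Why: Bromine–lithium exchange followed by the Weinreb ketone synthesis gives 1,2-addition to a chelated adduct that cannot over-add, and the cold acid quench releases the enone while protonating the liberated amine so that it cannot add to the chalcone.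

Step 5
Reactants: 12 chalcone bis-ether
Product: 15 (2S)-2-{4-[(tert-butyldimethylsilyl)oxy]phenyl}-7-hydroxy-6,8-bis(3-methylbut-2-en-1-yl)-2,3-dihydro-4H-chromen-4-one, via monoprenyl chalcone 13 (not isolated), via diprenyl chalcone 14 (not isolated)
Conditions: PhMe (degassed, 0.05 M), sealed base-washed tube, 125 °C, dark; cool to 0 °C; then the N-[3,5-bis(trifluoromethyl)phenyl]thiourea of either 9-amino-9-deoxy-epi-quinidine or 9-amino-9-deoxy-epi-quinine (20 mol %; pseudoenantiomer chosen for the (2S) product), 0 °C
Reagents that add atoms: none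
Why: On heating, the crowded O-2' ether undergoes an aromatic Claisen [3,3] shift to its only open ortho carbon C-3' and re-aromatises to 13, the O-4' ether then shifts to C-5' to give 14, and each shift inverts the allyl unit so that a tertiary O-(1,1-dimethylallyl) group becomes a C-prenyl group. Neutral toluene offers no catalyst for conjugate addition, so 14, with its freed 2'-OH hydrogen-bonded to the carbonyl, should persist until the bifunctional catalyst is added cold; the quinuclidine nitrogen then takes up the 2'-OH proton while the thiourea N–H pair binds the carbonyl oxygen, the phenol oxygen adds to the enone β-carbon, and the enol is protonated to the ketone. The closest known reaction types are the tandem aromatic Claisen/6-endo cyclisation that gives 8-allyl- and 8-prenylchromones and the cinchona-thiourea-catalysed enantioselective cyclisation of 2'-hydroxychalcones to flavanones, here run one after the other in one flask. Ring C, the only ring formed, closes in the 6-endo-trig mode by making the O1–C2 bond. C2, the only stereocentre, is set by the catalyst, which holds the s-cis enone and the phenol in one chiral pocket so that oxygen reaches the Si face of the β-carbon, giving (2S). The step needs regiocontrol in both shifts (C-1' bears the acyl group, C-3' is filled by the first shift, and only C-5' remains for the second), choice of the 2'-OH over the 4'-OH (only the former can reach the β-carbon, and the latter is flanked by two prenyl groups), and kinetic control of a reversible addition (low temperature, work-up before equilibration).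

Step 6
Reactants: 15 (2S)-silyl flavanone
Product: 16 (2S)-7-hydroxy-2-(4-hydroxyphenyl)-6,8-bis(3-methylbut-2-en-1-yl)-2,3-dihydro-4H-chromen-4-one (target)
Conditions: HF·pyridine, pyridine, THF, 0 °C
Reagents that add atoms: none
Why: Fluoride cleavage of the aryl silyl ether in a pyridine-buffered, weakly acidic medium spares the prenyl groups and avoids the base-induced ring opening to the chalcone that would racemise C2.

**Compound list**
1 | 2-methylbut-3-en-2-ol | C=CC(C)(C)O | starting material
2 | lithium 2-methylbut-3-en-2-olate | [Li+].[O-]C(C)(C)C=C | intermediate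
3 | isobutyl 2-methylbut-3-en-2-yl carbonate | C=CC(C)(C)OC(=O)OCC(C)C | intermediate
4 | 4-bromoresorcinol (4-bromobenzene-1,3-diol) | Oc1ccc(Br)c(O)c1 | starting material
5 | 1-bromo-2,4-bis[(2-methylbut-3-en-2-yl)oxy]benzene | C=CC(C)(C)Oc1ccc(Br)c(OC(C)(C)C=C)c1 | intermediate
6 | 4-[(tert-butyldimethylsilyl)oxy]benzaldehyde | O=Cc1ccc(O[Si](C)(C)C(C)(C)C)cc1 | starting material
7 | diethyl {2-[methoxy(methyl)amino]-2-oxoethyl}phosphonate | CCOP(=O)(CC(=O)N(C)OC)OCC | starting material
8 | sodium carbanion of phosphonate 7 | [Na+].CCOP(=O)([CH-]C(=O)N(C)OC)OCC | intermediate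
9 | (E)-3-{4-[(tert-butyldimethylsilyl)oxy]phenyl}-N-methoxy-N-methylprop-2-enamide | CON(C)C(=O)/C=C/c1ccc(O[Si](C)(C)C(C)(C)C)cc1 | intermediate
10 | {2,4-bis[(2-methylbut-3-en-2-yl)oxy]phenyl}lithium | [Li]c1ccc(OC(C)(C)C=C)cc1OC(C)(C)C=C | intermediate
11 | tetrahedral lithium adduct of 10 and 9 (racemic at the new carbon) | [Li]OC(/C=C/c1ccc(O[Si](C)(C)C(C)(C)C)cc1)(N(C)OC)c1ccc(OC(C)(C)C=C)cc1OC(C)(C)C=C | intermediate
12 | (E)-1-{2,4-bis[(2-methylbut-3-en-2-yl)oxy]phenyl}-3-{4-[(tert-butyldimethylsilyl)oxy]phenyl}prop-2-en-1-one | C=CC(C)(C)Oc1ccc(C(=O)/C=C/c2ccc(O[Si](C)(C)C(C)(C)C)cc2)c(OC(C)(C)C=C)c1 | intermediate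
13 | (E)-1-{2-hydroxy-3-(3-methylbut-2-en-1-yl)-4-[(2-methylbut-3-en-2-yl)oxy]phenyl}-3-{4-[(tert-butyldimethylsilyl)oxy]phenyl}prop-2-en-1-one | C=CC(C)(C)Oc1ccc(C(=O)/C=C/c2ccc(O[Si](C)(C)C(C)(C)C)cc2)c(O)c1CC=C(C)C | intermediate
14 | (E)-1-[2,4-dihydroxy-3,5-bis(3-methylbut-2-en-1-yl)phenyl]-3-{4-[(tert-butyldimethylsilyl)oxy]phenyl}prop-2-en-1-one | CC(C)=CCc1cc(C(=O)/C=C/c2ccc(O[Si](C)(C)C(C)(C)C)cc2)c(O)c(CC=C(C)C)c1O | intermediate
15 | (2S)-2-{4-[(tert-butyldimethylsilyl)oxy]phenyl}-7-hydroxy-6,8-bis(3-methylbut-2-en-1-yl)-2,3-dihydro-4H-chromen-4-one | CC(C)=CCc1cc2c(c(CC=C(C)C)c1O)O[C@H](c1ccc(O[Si](C)(C)C(C)(C)C)cc1)CC2=O | intermediate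
16 | (2S)-7-hydroxy-2-(4-hydroxyphenyl)-6,8-bis(3-methylbut-2-en-1-yl)-2,3-dihydro-4H-chromen-4-one | CC(C)=CCc1cc2c(c(CC=C(C)C)c1O)O[C@H](c1ccc(O)cc1)CC2=O | target

**Step count**
Total steps: 6. Longest linear sequence: 5 (steps 1, 2, 4, 5, 6).

**Steps most likely to fail**

1. Step 5.
- What may go wrong in the cold stage:
  - Facial discrimination may be weak on an enone that carries no extra activating group.
  - Turnover may be slow because the acidic 4'-OH ties up the quinuclidine.
  - Enantiopurity may erode through reversible ring opening.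
- What may go wrong in the hot stage: part of the tertiary ether may be lost as isoprene.
- Fallback: ring closure is separated from enantioselection.
  - Setting out from 12, the same thermal double Claisen shift is run.
  - The ring is then closed with an achiral base (catalytic quinuclidine, PhMe, 40 °C) to give the racemic silyl flavanone F1.
  - F1 is resolved kinetically by Noyori-type asymmetric transfer hydrogenation with RuCl[(R,R)-TsDPEN](p-cymene), HCO2H/Et3N, EtOAc, rt.
  - The (2R) ketone is the matched substrate and should be reduced to the cis-(2R,4R)-flavan-4-ol F2.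
  - The (2S) ketone stays behind, is separated by chromatography, and the route is rejoined at 15.

2. Step 2.
- What may go wrong:
  - The kinetic tertiary ether may drift to the linear prenyl ether through re-ionisation by palladium.
  - The hindered OH next to bromine may be incompletely alkylated.
  - The resorcinol ring may undergo C-allylation.
- Fallback: the tertiary ether is built at the alkyne oxidation level.
  - Setting out from 4, copper-catalysed propargylic substitution (3-chloro-3-methylbut-1-yne, CuCl2 cat., DBU, MeCN, 0 °C) should give 1-bromo-2,4-bis[(2-methylbut-3-yn-2-yl)oxy]benzene F3.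
  - Semi-hydrogenation (H2, Pd/CaCO3–Pb(OAc)2 Lindlar catalyst, quinoline, EtOAc) converts both alkynes to vinyl groups, and the route is rejoined at 5.

3. Step 4.
- What may go wrong:
  - The aryllithium may add to the cinnamoyl unit in conjugate fashion.
  - The ortho-hindered aryllithium may attack the amide sluggishly at −78 °C.
  - On warming, the aryllithium may cyclise onto its own vinyl group (5-exo carbolithiation).
- Fallback: a more reactive electrophile is used, with a later oxidation.
  - Setting out from 9, reduction with i-Bu2AlH (THF, −78 °C) gives (E)-3-{4-[(tert-butyldimethylsilyl)oxy]phenyl}prop-2-enal F4.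
  - Addition of aryllithium 10 (from 5, n-BuLi, −78 °C) gives the racemic allylic alcohol F5 by 1,2-addition.
  - Oxidation with MnO2 (CH2Cl2, rt) rejoins the route at 12.

**Further compounds**
F1 | step 5 | racemic 2-{4-[(tert-butyldimethylsilyl)oxy]phenyl}-7-hydroxy-6,8-bis(3-methylbut-2-en-1-yl)-2,3-dihydro-4H-chromen-4-one | CC(C)=CCc1cc2c(c(CC=C(C)C)c1O)OC(c1ccc(O[Si](C)(C)C(C)(C)C)cc1)CC2=O
F2 | step 5 | (2R,4R)-2-{4-[(tert-butyldimethylsilyl)oxy]phenyl}-6,8-bis(3-methylbut-2-en-1-yl)-3,4-dihydro-2H-chromene-4,7-diol | CC(C)=CCc1cc2c(c(CC=C(C)C)c1O)O[C@@H](c1ccc(O[Si](C)(C)C(C)(C)C)cc1)C[C@H]2O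
F3 | step 2 | 1-bromo-2,4-bis[(2-methylbut-3-yn-2-yl)oxy]benzene | C#CC(C)(C)Oc1ccc(Br)c(OC(C)(C)C#C)c1
F4 | step 4 | (E)-3-{4-[(tert-butyldimethylsilyl)oxy]phenyl}prop-2-enal | O=C/C=C/c1ccc(O[Si](C)(C)C(C)(C)C)cc1
F5 | step 4 | racemic (E)-1-{2,4-bis[(2-methylbut-3-en-2-yl)oxy]phenyl}-3-{4-[(tert-butyldimethylsilyl)oxy]phenyl}prop-2-en-1-ol | OC(/C=C/c1ccc(O[Si](C)(C)C(C)(C)C)cc1)c1ccc(OC(C)(C)C=C)cc1OC(C)(C)C=C
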